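# Proposed synthesis of CNP0103636.1: epicatechin-(4β→6)-epiafzelechin-(4β→8)-epicatechin-(4β→6)-epicatechin

## Analysis of the target

The target is a linear proanthocyanidin tetramer of four 2-arylchroman-3-ol units, numbered 1 to 4 from the upper end: units 1, 3 and 4 are epicatechin (3,4-dihydroxyphenyl ring B) and unit 2 is epiafzelechin (4-hydroxyphenyl ring B). The interflavan bonds run from C4 of unit 1 to C6 of unit 2, from C4 of unit 2 to C8 of unit 3 and from C4 of unit 3 to C6 of unit 4, and unit 4 keeps a CH2 group at C4. There are eleven stereocentres: C2 and C3 of every unit are (2R,3R), with aryl group and oxygen cis on ring C, and each of the three substituted C4 centres carries its aryl group β, trans to the oxygen on the adjacent C3. Fifteen phenols and four secondary alcohols make the free compound sensitive to air and base, C2 can epimerise in base and the doubly benzylic C4–aryl bonds cleave in acid, so the polyphenol has to be unmasked last under neutral conditions. Two features make the synthesis hard: two of the three links end on C6, whereas ring A of a flavan captures a C4 cation preferentially at C8, and ring B of unit 2 does not occur in an abundant natural monomer. The plan rests on ring C of unit 4, where the benzylic CH2 (C4) on C4a lies ortho to the ether oxygen on C8a and the C3–C2 pair carries oxygen and aryl cis; this is the pattern left when the C=C bond of a Z 2-arylvinyl ester adds across the C=C–C=O unit of an ortho-quinone methide. With ring C removed, ring A of unit 4 is a 3,5-dioxygenated phenol that is symmetric about the axis through its hydroxyl carbon and the carbon bonded to unit 3, so the 4→6 connectivity is fixed before ring C exists. Ring C of unit 2 shows the same pattern once its bond to unit 3 is cut, so the disconnection can be used twice.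

## Retrosynthetic reasoning

**32 ⇐ 31 ⇐ 30.** The free polyphenol is released in the last step. In 31 every protected oxygen is a benzyl ether (seventeen) and the three halogens sit on aromatic carbons, so one hydrogenolysis should remove all of them. The pivalate on O3 of unit 2 in 30 is removed one step earlier with a hydride reagent, which avoids hydroxide or alkoxide next to the C2 centres.

**30 ⇐ 29 + 21.** The bond cut is C4 (unit 2)–C8 (unit 3). It is the only 4→8 link, the orientation ring A adopts without help, and cutting it gives two dimers of similar size. Forward, the C4 ether of 29 is ionised and C8 of unit 3 in 21 attacks trans to the C3 pivalate. The chlorine on C8 of unit 4 in 21 removes the only competing C8 position. The bromines on C8 of both units of 29 keep the electrophile from alkylating itself. Closing ring C of unit 2 onto a preformed unit 2–unit 3 bond was not pursued. The methide carbon would then carry the whole unit 3 aryl group, and the C3/C4 relation would depend on an endo/exo preference that the substrate does not fix.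

**21 ⇐ 19 ⇐ 18 ⇐ 17.** These are three functional-group changes on the lower dimer. The bromine on C8 of unit 3 is exchanged for lithium and protonated (through 20), which frees the nucleophilic position while the chlorine stays. The chlorine is put on C8 of unit 4 in 18 while C8 of unit 3 is still occupied by bromine. The pivalate of 17 is removed first so that no ester meets the organolithium.

**17 ⇐ 11 + 15 (key disconnection).** O1–C2 and C3–C4 of unit 4 are cut together. This leads to the ortho-hydroxybenzyl alcohol 11, which reacts as its quinone methide 16, and the Z enol pivalate 15, which brings ring B, C2 and C3. Cutting here instead of at the interflavan bond removes the C6/C8 question, and the CH2 at C4 removes any endo/exo question. The gain is one ring, two bonds and two stereocentres. The forward reaction must carry the Z geometry into the 2,3-cis relation and choose one face of the alkene.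

**29 ⇐ 28 ⇐ 26 + 24.** The leaving group on C4 of unit 2 in 29 comes from benzylic oxidation of the CH2 group of 28. Ring C of unit 2 in 28 is cut in the same way as in the key step, giving the benzylic alcohol 26 (reacting as quinone methide 27) and the Z enol pivalate 24 with the 4-benzyloxyphenyl ring. The flavan unit already present in 26 becomes unit 1.

**11 ⇐ 10 and 26 ⇐ 25 ⇐ 10.** Both benzylic alcohols come from the salicylaldehyde 10, which is the stable branch point. Reduction gives 11. For the upper half, the halogen that must cap C8 of unit 2 is introduced on 10 to give 25, because the one hydrogen left on that ring is ortho to a free phenol and is the most reactive site in the molecule. In the lower half the corresponding halogen is put on after the key step, so that the key step runs on the unsubstituted quinone methide 16.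

**10 ⇐ 9 ⇐ 8 ⇐ 5 + 7.** The formyl group is placed ortho to the hydroxyl of the symmetric phenol 9, whose two ortho positions are equivalent. Phenol 9 is the desilylated form of 8. In 8 the C4–aryl bond is cut: forward, the C4 cation from 5 attacks arene 7 at the carbon between its two benzyloxy groups, trans to the 3-benzyloxy group. The bulky silyl ether shields the other two ring positions of 7, and the bromine on C8 of 5 keeps the electrophile from reacting with itself.

**5 ⇐ 4 ⇐ 3 ⇐ 2 ⇐ 1 and 7 ⇐ 6.** The upper flavan unit comes from natural 1 with C2 and C3 already correct, by benzylation, C4 oxidation, 3-O-benzylation and C8 bromination. Arene 7 is the silyl ether of 6.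

**15 ⇐ 13 + 14, 13 ⇐ 12; 24 ⇐ 23 + 14, 23 ⇐ 22.** The Z enol esters come from anti-Markovnikov addition of acid 14 to the terminal alkynes 13 and 23, and these from aldehydes 12 and 22 by one-carbon homologation.

## Alternatives that were turned down

Alternative 1: closure of ring C of unit 1 through a cation at C4.
- Disconnection: the C4–C4a bond of unit 1.
- Forward key step: an open-chain precursor has a benzylic hydroxyl on the future C4, which already bears the trioxygenated aryl group that later becomes ring A of unit 2. Acid ionises it, and the position ortho to the ether oxygen of the future ring A of unit 1 attacks the cation in an intramolecular Friedel–Crafts alkylation. The product is A1, penta-O-benzyl-epicatechin with a 2,6-bis(benzyloxy)-4-(triisopropylsilyloxy)phenyl group on C4β.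
- For: the aryl group is on C4 by construction, so no site has to be chosen on a silyloxy arene. On this point it is stronger than step 6 of the chosen route, which relies on steric shielding. It is also independent of natural supply.
- Against: A1 is compound 8 without its bromine. The key step would be spent on a ring and on stereocentres that 1 already supplies. The C4 configuration would have to come from the conformation of a ring-closing transition state, not from attack on a formed ring trans to an axial C3 substituent. Rings C of the second and fourth units would still have to be made.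
- Comparison: the chosen route reaches the same kind of intermediate in six steps from 1 and puts its new chemistry where no natural building block helps.

Alternative 2: aryne insertion into a chiral carboxylic acid.
- Disconnection: O1–C8a and C4–C4a of unit 4, the two bonds from ring A to the three-carbon chain.
- Forward key step: fluoride unmasks an aryne across C4a–C8a of the future ring A. The carboxylate of an enantiopure acid that carries C2, C3 (as an acetonide) and ring B adds through oxygen to C8a, and the aryl anion at C4a then attacks the acyl carbon. The net insertion gives the ortho-hydroxyaryl ketone A2.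
- For: C2 and C3 arrive with secure absolute configuration from a separately made building block, which is stronger than a catalyst-controlled face selection. The benzyloxy group next to the aryne directs the orientation of the addition.
- Against: no ring is closed. C4 arrives as a ketone that must be reduced to CH2 in the presence of many benzyl ethers and an aryl bromide. O1–C2 must still be closed at a benzylic carbon with the 2,3-cis relation. The aryne precursor has to be built on a hindered, fully substituted ring.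
- Comparison: the chosen step forms both bonds and the ring at the correct oxidation level in one operation. In place of secure absolute configuration it offers a wrong-face product that is a separable diastereomer.

Alternative 3: quinone methide–enamine annulation of the central pyran ring.
- Disconnection: C3–C4 and O1–C2 of unit 2, with both neighbouring interflavan bonds already present.
- Forward key step: a carbinol that links ring A of unit 2 to C8 of unit 3 gives the ortho-quinone methide under mild acid. The enamine formed from benzyloxyacetaldehyde A4 and a chiral secondary-amine catalyst adds to the methide carbon (C3–C4), and the phenol oxygen closes on the aldehyde carbon (O1–C2) to give the lactol A3.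
- For: it is the most convergent cut, joining the two halves while the ring forms. Amine-catalysed additions to ortho-quinone methides are an established class, so precedent is stronger than for the chosen key step.
- Against: A3 has no aryl group on C2 and is a mixture of anomers. The 4-benzyloxyphenyl group must be introduced later cis to O3, the hardest relation in the unit. The methide carbon carries the whole lower dimer as its aryl group. The risk falls late, on material that contains both halves.
- Comparison: the chosen route sets 2,3-cis through alkene geometry on a small precursor and uses the same reaction type twice from one aldehyde, 10. It gives up ring formation at the centre and regains convergence by joining the two dimers through a C4–C8 cation coupling.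

Key step: step 12

## Remarks (assumptions on the chemistry)

- 3,5-Bis(benzyloxy)phenol (6) is taken as a purchasable compound.
- The sense of face selection of the chiral phosphoric acid with this dienophile class cannot be predicted with confidence. The acid is to be used as the enantiomer that delivers the drawn configuration in a first trial.
- The C4 ethers 3, 4, 5 and 29 are drawn 4β. This centre is erased on ionisation.

## Steps

Step 1
Reactants: 1 (−)-epicatechin
Product: 2 5,7,3′,4′-tetra-O-benzyl-(−)-epicatechin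
Conditions: BnBr (4.4 equiv), K2CO3, DMF, 0 °C → rt
Reagents that add atoms: benzyl bromide, BrCc1ccccc1
Why: Williamson etherification under a weak carbonate base alkylates only the four phenols; the C3 alcohol is not deprotonated and no stereocentre is touched.

Step 2
Reactants: 2 5,7,3′,4′-tetra-O-benzyl-(−)-epicatechin
Product: 3 4β-(2-ethoxyethoxy)-5,7,3′,4′-tetra-O-benzyl-(−)-epicatechin
Conditions: DDQ (2 equiv), HOCH2CH2OEt (5 equiv), CH2Cl2, rt
Reagents that add atoms: 2-ethoxyethanol, CCOCCO
Why: Benzylic oxidation by hydride abstraction: DDQ removes the C4 hydrogen aligned with the electron-rich ring A and the cation is trapped by the alcohol trans to the axial C3 hydroxyl (4β); this centre only serves as a leaving-group site.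

Step 3
Reactants: 3 4β-(2-ethoxyethoxy)-5,7,3′,4′-tetra-O-benzyl-(−)-epicatechin
Product: 4 4β-(2-ethoxyethoxy)-3,5,7,3′,4′-penta-O-benzyl-(−)-epicatechin
Conditions: NaH, BnBr, Bu4NI (cat.), DMF, 0 °C → rt
Reagents that add atoms: benzyl bromide, BrCc1ccccc1
Why: Williamson etherification of the secondary alkoxide; the C4 ether is stable to base and, with no free phenol left, there is no pathway for C2 epimerisation.

Step 4
Reactants: 4 4β-(2-ethoxyethoxy)-3,5,7,3′,4′-penta-O-benzyl-(−)-epicatechin
Product: 5 8-bromo-4β-(2-ethoxyethoxy)-3,5,7,3′,4′-penta-O-benzyl-(−)-epicatechin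
Conditions: NBS (1.05 equiv), CH2Cl2, −78 → 0 °C
Reagents that add atoms: N-bromosuccinimide, O=C1CCC(=O)N1Br
Why: Electrophilic aromatic bromination goes to C8, the most reactive position of ring A (between O1 and a benzyloxy group); the bromine later keeps this unit from acting as a nucleophile.

Step 5
Reactants: 6 3,5-bis(benzyloxy)phenol
Product: 7 [3,5-bis(benzyloxy)phenoxy]triisopropylsilane
Conditions: i-Pr3SiCl, imidazole, DMF, rt
Reagents that add atoms: chlorotriisopropylsilane, CC(C)[Si](Cl)(C(C)C)C(C)C
Why: Standard silylation of a phenol; the bulky silyl group is chosen to shield both positions ortho to this oxygen in step 6.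

Step 6
Reactants: 5 8-bromo-4β-(2-ethoxyethoxy)-3,5,7,3′,4′-penta-O-benzyl-(−)-epicatechin; 7 [3,5-bis(benzyloxy)phenoxy]triisopropylsilane
Product: 8 8-bromo-3,5,7,3′,4′-penta-O-benzyl-4β-[2,6-bis(benzyloxy)-4-(triisopropylsilyloxy)phenyl]-(−)-epicatechin
Conditions: Me3SiOTf (0.2 equiv), 7 (3 equiv), CH2Cl2, −78 → −40 °C
Reagents that add atoms: none
Why: Friedel–Crafts alkylation: the Lewis acid ionises the C4–O bond and arene 7 attacks the benzylic cation trans to the axial 3-benzyloxy group, which sets C4 as 4β. Attack should go to the carbon between the two benzyloxy groups because the triisopropylsilyl group shields its two ortho positions, and the bromine on C8 keeps 5 from condensing with itself.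

Step 7
Reactants: 8 8-bromo-3,5,7,3′,4′-penta-O-benzyl-4β-[2,6-bis(benzyloxy)-4-(triisopropylsilyloxy)phenyl]-(−)-epicatechin
Product: 9 8-bromo-3,5,7,3′,4′-penta-O-benzyl-4β-[2,6-bis(benzyloxy)-4-hydroxyphenyl]-(−)-epicatechin
Conditions: Bu4NF, AcOH, THF, 0 °C
Reagents that add atoms: none
Why: Fluoride cleavage of the aryl silyl ether, buffered so that the phenoxide is protonated at once; the phenol formed has two equivalent ortho positions.

Step 8
Reactants: 9 8-bromo-3,5,7,3′,4′-penta-O-benzyl-4β-[2,6-bis(benzyloxy)-4-hydroxyphenyl]-(−)-epicatechin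
Product: 10 8-bromo-3,5,7,3′,4′-penta-O-benzyl-4β-[2,6-bis(benzyloxy)-3-formyl-4-hydroxyphenyl]-(−)-epicatechin
Conditions: MgCl2, Et3N, (CH2O)n, THF, reflux
Reagents that add atoms: formaldehyde (as paraformaldehyde), C=O
Why: Casnati–Skattebøl ortho-formylation: the magnesium phenoxide delivers formaldehyde to the ortho carbon and hydride transfer to a second formaldehyde gives the aldehyde; the two ortho positions are equivalent and there is no other free phenol.

Step 9
Reactants: 10 8-bromo-3,5,7,3′,4′-penta-O-benzyl-4β-[2,6-bis(benzyloxy)-3-formyl-4-hydroxyphenyl]-(−)-epicatechin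
Product: 11 8-bromo-3,5,7,3′,4′-penta-O-benzyl-4β-[2,6-bis(benzyloxy)-4-hydroxy-3-(hydroxymethyl)phenyl]-(−)-epicatechin
Conditions: NaBH4, THF/MeOH, 0 °C
Reagents that add atoms: none
Why: Borohydride reduction of the aldehyde; aryl bromide and ethers are inert. The ortho-hydroxybenzyl alcohol is acid-sensitive and is used without storage.

Step 10
Reactants: 12 3,4-bis(benzyloxy)benzaldehyde
Product: 13 1,2-bis(benzyloxy)-4-ethynylbenzene
Conditions: dimethyl (1-diazo-2-oxopropyl)phosphonate, K2CO3, MeOH, rt
Reagents that add atoms: dimethyl (1-diazo-2-oxopropyl)phosphonate (Ohira–Bestmann reagent), CC(=O)C(=[N+]=[N-])P(=O)(OC)OC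
Why: Seyferth–Gilbert homologation in the Ohira–Bestmann form: methanolysis frees the diazomethylphosphonate, which converts the aldehyde into the terminal alkyne with loss of nitrogen.

Step 11
Reactants: 13 1,2-bis(benzyloxy)-4-ethynylbenzene; 14 pivalic acid
Product: 15 (Z)-2-[3,4-bis(benzyloxy)phenyl]vinyl pivalate
Conditions: Ru(η3-C4H7)2(Ph2P(CH2)4PPh2) (2 mol %), PhMe, 50 °C
Reagents that add atoms: none
Why: Ruthenium-catalysed anti-Markovnikov addition of a carboxylic acid to a terminal alkyne through a vinylidene complex; this catalyst class gives the Z enol ester from aryl acetylenes. The Z purity matters because it becomes the 2,3-cis relation.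

Step 12
Reactants: 11 8-bromo-3,5,7,3′,4′-penta-O-benzyl-4β-[2,6-bis(benzyloxy)-4-hydroxy-3-(hydroxymethyl)phenyl]-(−)-epicatechin; 15 (Z)-2-[3,4-bis(benzyloxy)phenyl]vinyl pivalate
Product: 17 [8-bromo-3,5,7,3′,4′-penta-O-benzyl-epicatechin]-(4β→6)-[5,7,3′,4′-tetra-O-benzyl-epicatechin 3-O-pivalate], via ortho-quinone methide 16 (not isolated)
Conditions: 3,3′-bis(2,4,6-triisopropylphenyl)-1,1′-binaphthyl-2,2′-diyl hydrogen phosphate (10 mol %, the enantiomer that gives 2R,3R in the new ring), 15 (3 equiv), 5 Å MS, PhMe, −20 °C → rt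
Reagents that add atoms: none
Why: Proposed new method: the chiral phosphoric acid protonates the benzylic hydroxyl of 11, water is taken up by the sieves and ortho-quinone methide 16 forms, bound to the phosphate through its carbonyl oxygen; the closest known reaction type is the Brønsted-acid-catalysed inverse-electron-demand [4+2] cycloaddition of ortho-quinone methides with styrenes, enamides and enol ethers, and what is new is a Z enol ester of an arylacetaldehyde as the 2π component. The two bonds should form with unequal timing: the ester-bearing alkene carbon of 15 attacks the electrophilic exocyclic CH2 of 16 (bond C3–C4), and the cationic character that builds on the aryl-bearing carbon is delocalised into the para-benzyloxy group, which the acyloxy group could not match in the opposite orientation, so the aryl group ends on C2 and the pivalate on C3. Ring C of unit 4 then closes when the ring A oxygen bonds to that benzylic carbon (O1–C2), overall a [4+2] closure of a six-membered ring and, in the stepwise limit, a 6-exo-trig capture of the benzylic cation by the phenolic oxygen. The 2,3-cis relation follows from the Z geometry of 15, because both new bonds form on the same face of the alkene. The absolute configuration (2R,3R) has to come from the catalyst, whose 3,3′-aryl groups must distinguish the two faces of 15 as it approaches the phosphate-bound 16. The flavan unit already present in 11 is a single enantiomer, so addition to the wrong face gives a diastereomer of 17 that can be removed by chromatography. No endo/exo question arises because the methide carbon carries two hydrogens, and no C6/C8 question arises because the hydroxymethyl group was placed on a phenol whose two ortho positions were equivalent. The selectivities needed are therefore orientation (secured by the aryl group), cis retention (secured by ring closure that is faster than bond rotation in a non-polar solvent at low temperature) and face selection (the open point).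

Step 13
Reactants: 17 [8-bromo-3,5,7,3′,4′-penta-O-benzyl-epicatechin]-(4β→6)-[5,7,3′,4′-tetra-O-benzyl-epicatechin 3-O-pivalate]
Product: 18 [8-bromo-3,5,7,3′,4′-penta-O-benzyl-epicatechin]-(4β→6)-[5,7,3′,4′-tetra-O-benzyl-epicatechin]
Conditions: i-Bu2AlH (3 equiv), CH2Cl2, −78 °C
Reagents that add atoms: none
Why: Reductive cleavage of the hindered ester by hydride avoids basic hydrolysis; aryl bromide and benzyl ethers are inert, and the ester is removed before any organolithium is used.

Step 14
Reactants: 18 [8-bromo-3,5,7,3′,4′-penta-O-benzyl-epicatechin]-(4β→6)-[5,7,3′,4′-tetra-O-benzyl-epicatechin]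
Product: 19 [8-bromo-3,5,7,3′,4′-penta-O-benzyl-epicatechin]-(4β→6)-[8-chloro-5,7,3′,4′-tetra-O-benzyl-epicatechin]
Conditions: NCS (1.05 equiv), CH2Cl2/MeCN, 0 °C → rt
Reagents that add atoms: N-chlorosuccinimide, O=C1CCC(=O)N1Cl
Why: Electrophilic aromatic chlorination: the only free positions on the trioxygenated rings are C8 of the lower unit and C6 of the upper unit, and the latter lies between two benzyloxy groups on a ring deactivated by bromine, so chlorine should enter C8 of the lower unit. It blocks that position in step 22.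

Step 15
Reactants: 19 [8-bromo-3,5,7,3′,4′-penta-O-benzyl-epicatechin]-(4β→6)-[8-chloro-5,7,3′,4′-tetra-O-benzyl-epicatechin]
Product: 21 [3,5,7,3′,4′-penta-O-benzyl-epicatechin]-(4β→6)-[8-chloro-5,7,3′,4′-tetra-O-benzyl-epicatechin], via aryllithium alkoxide 20 (not isolated)
Conditions: n-BuLi (2.5 equiv), THF, −78 °C; then MeOH
Reagents that add atoms: none
Why: Bromine–lithium exchange: the first equivalent of base deprotonates the alcohol and the second exchanges the aryl bromide, which is much faster than any reaction of the aryl chloride or the benzyl ethers at −78 °C; protonation leaves C8 of the upper unit as C–H.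

Step 16
Reactants: 22 4-(benzyloxy)benzaldehyde
Product: 23 1-(benzyloxy)-4-ethynylbenzene
Conditions: dimethyl (1-diazo-2-oxopropyl)phosphonate, K2CO3, MeOH, rt
Reagents that add atoms: dimethyl (1-diazo-2-oxopropyl)phosphonate (Ohira–Bestmann reagent), CC(=O)C(=[N+]=[N-])P(=O)(OC)OC
Why: Seyferth–Gilbert homologation in the Ohira–Bestmann form, as in step 10.

Step 17
Reactants: 23 1-(benzyloxy)-4-ethynylbenzene; 14 pivalic acid
Product: 24 (Z)-2-[4-(benzyloxy)phenyl]vinyl pivalate
Conditions: Ru(η3-C4H7)2(Ph2P(CH2)4PPh2) (2 mol %), PhMe, 50 °C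
Reagents that add atoms: none
Why: Ruthenium-catalysed anti-Markovnikov, Z-selective addition of the carboxylic acid to the terminal alkyne, as in step 11.

Step 18
Reactants: 10 8-bromo-3,5,7,3′,4′-penta-O-benzyl-4β-[2,6-bis(benzyloxy)-3-formyl-4-hydroxyphenyl]-(−)-epicatechin
Product: 25 8-bromo-3,5,7,3′,4′-penta-O-benzyl-4β-[2,6-bis(benzyloxy)-3-bromo-5-formyl-4-hydroxyphenyl]-(−)-epicatechin
Conditions: NBS (1.05 equiv), CH2Cl2/MeCN, −40 → 0 °C
Reagents that add atoms: N-bromosuccinimide, O=C1CCC(=O)N1Br
Why: Electrophilic aromatic bromination: the one hydrogen left on the pendant ring is ortho to the free phenol and to a benzyloxy group and para to the other benzyloxy group, so it is far more reactive than C6 of the bromine-bearing ring A or the dialkoxyphenyl ring. The halogen is introduced at the aldehyde stage because a formyl-bearing carbon, unlike a hydroxymethyl-bearing one, is not prone to ipso substitution; this bromine becomes the C8 cap of the epiafzelechin unit.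

Step 19
Reactants: 25 8-bromo-3,5,7,3′,4′-penta-O-benzyl-4β-[2,6-bis(benzyloxy)-3-bromo-5-formyl-4-hydroxyphenyl]-(−)-epicatechin
Product: 26 8-bromo-3,5,7,3′,4′-penta-O-benzyl-4β-[2,6-bis(benzyloxy)-3-bromo-4-hydroxy-5-(hydroxymethyl)phenyl]-(−)-epicatechin
Conditions: NaBH4, THF/MeOH, 0 °C
Reagents that add atoms: none
Why: Borohydride reduction of the aldehyde, as in step 9; both aryl bromides are inert and the product is used without storage.

Step 20
Reactants: 26 8-bromo-3,5,7,3′,4′-penta-O-benzyl-4β-[2,6-bis(benzyloxy)-3-bromo-4-hydroxy-5-(hydroxymethyl)phenyl]-(−)-epicatechin; 24 (Z)-2-[4-(benzyloxy)phenyl]vinyl pivalate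
Product: 28 [8-bromo-3,5,7,3′,4′-penta-O-benzyl-epicatechin]-(4β→6)-[8-bromo-5,7,4′-tri-O-benzyl-epiafzelechin 3-O-pivalate], via brominated ortho-quinone methide 27 (not isolated)
Conditions: 3,3′-bis(2,4,6-triisopropylphenyl)-1,1′-binaphthyl-2,2′-diyl hydrogen phosphate (10 mol %, the enantiomer that gives 2R,3R in the new ring), 24 (3 equiv), 5 Å MS, PhMe, −20 °C → rt
Reagents that add atoms: none
Why: Proposed new method: acid-catalysed dehydration of 26 gives quinone methide 27, which should add the Z enol ester 24 in the same asynchronous [4+2] manner as in step 12, the closest known reaction type again being the Brønsted-acid-catalysed cycloaddition of ortho-quinone methides with styrenes and enol ethers; the bromine next to the carbonyl carbon lowers the LUMO of the heterodiene and does not change the orientation, which the 4-benzyloxyphenyl group directs (aryl on C2, pivalate on C3). The Z geometry of 24 gives the 2,3-cis relation and the catalyst has to select the face for (2R,3R); a wrong-face adduct is again a separable diastereomer. The ring formed is ring C of the epiafzelechin unit, with the bromine on its C8.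

Step 21
Reactants: 28 [8-bromo-3,5,7,3′,4′-penta-O-benzyl-epicatechin]-(4β→6)-[8-bromo-5,7,4′-tri-O-benzyl-epiafzelechin 3-O-pivalate]
Product: 29 [8-bromo-3,5,7,3′,4′-penta-O-benzyl-epicatechin]-(4β→6)-[8-bromo-4β-(2-ethoxyethoxy)-5,7,4′-tri-O-benzyl-epiafzelechin 3-O-pivalate]
Conditions: DDQ (3 equiv), HOCH2CH2OEt (5 equiv), CH2Cl2, rt
Reagents that add atoms: 2-ethoxyethanol, CCOCCO
Why: Benzylic oxidation by hydride abstraction at the CH2 group of the lower unit, whose pseudo-axial hydrogen overlaps with a ring A that still carries three oxygen donors; the C4 hydrogen of the upper unit is flanked by two ortho-disubstituted aryl groups and lies near the plane of its ring A, so it is neither accessible nor aligned. The bromine slows the oxidation somewhat, hence the excess of DDQ; the alcohol adds trans to the pivalate.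

Step 22
Reactants: 29 [8-bromo-3,5,7,3′,4′-penta-O-benzyl-epicatechin]-(4β→6)-[8-bromo-4β-(2-ethoxyethoxy)-5,7,4′-tri-O-benzyl-epiafzelechin 3-O-pivalate]; 21 [3,5,7,3′,4′-penta-O-benzyl-epicatechin]-(4β→6)-[8-chloro-5,7,3′,4′-tetra-O-benzyl-epicatechin]
Product: 30 [8-bromo-3,5,7,3′,4′-penta-O-benzyl-epicatechin]-(4β→6)-[8-bromo-5,7,4′-tri-O-benzyl-epiafzelechin 3-O-pivalate]-(4β→8)-[3,5,7,3′,4′-penta-O-benzyl-epicatechin]-(4β→6)-[8-chloro-5,7,3′,4′-tetra-O-benzyl-epicatechin]
Conditions: Me3SiOTf (0.2 equiv), 21 (2 equiv), CH2Cl2, −78 → −40 °C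
Reagents that add atoms: none
Why: Friedel–Crafts coupling of a C4-activated flavan with ring A of another: the Lewis acid ionises the C4–O bond of the epiafzelechin unit, the axial C3 pivalate blocks (and can bridge) the α face, and C8 of the upper unit of 21 attacks from the β face, which sets the new C4 centre trans to O3. In 21 only C8 and C6 of that unit are free on activated rings, and C8, next to O1, is the position used in known 4→8 couplings; all C8 positions of 29 are capped, so it cannot condense with itself.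

Step 23
Reactants: 30 [8-bromo-3,5,7,3′,4′-penta-O-benzyl-epicatechin]-(4β→6)-[8-bromo-5,7,4′-tri-O-benzyl-epiafzelechin 3-O-pivalate]-(4β→8)-[3,5,7,3′,4′-penta-O-benzyl-epicatechin]-(4β→6)-[8-chloro-5,7,3′,4′-tetra-O-benzyl-epicatechin]
Product: 31 [8-bromo-3,5,7,3′,4′-penta-O-benzyl-epicatechin]-(4β→6)-[8-bromo-5,7,4′-tri-O-benzyl-epiafzelechin]-(4β→8)-[3,5,7,3′,4′-penta-O-benzyl-epicatechin]-(4β→6)-[8-chloro-5,7,3′,4′-tetra-O-benzyl-epicatechin]
Conditions: i-Bu2AlH (4 equiv), CH2Cl2, −78 °C
Reagents that add atoms: none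
Why: Reductive cleavage of the pivalate by hydride, as in step 13; no base touches the C2 centres and the aryl halides are inert.

Step 24
Reactants: 31 [8-bromo-3,5,7,3′,4′-penta-O-benzyl-epicatechin]-(4β→6)-[8-bromo-5,7,4′-tri-O-benzyl-epiafzelechin]-(4β→8)-[3,5,7,3′,4′-penta-O-benzyl-epicatechin]-(4β→6)-[8-chloro-5,7,3′,4′-tetra-O-benzyl-epicatechin]
Product: 32 CNP0103636.1 (epicatechin-(4β→6)-epiafzelechin-(4β→8)-epicatechin-(4β→6)-epicatechin)
Conditions: H2 (1 atm), Pd(OH)2/C, Et3N (3.3 equiv), THF/MeOH/H2O, rt
Reagents that add atoms: none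
Why: Hydrogenolysis of the seventeen benzyl ethers together with hydrodehalogenation of the two aryl bromides and the aryl chloride on palladium; the amine takes up the hydrogen halides so that the acid-labile interflavan bonds are not exposed to acid. No stereocentre is involved.

## Compound list

1 | (−)-epicatechin | O[C@@H]1Cc2c(O)cc(O)cc2O[C@@H]1c3ccc(O)c(O)c3 | starting material
2 | 5,7,3′,4′-tetra-O-benzyl-(−)-epicatechin | c1c(OCc9ccccc9)cc(OCc9ccccc9)c2c1O[C@H](c3ccc(OCc9ccccc9)c(OCc9ccccc9)c3)[C@H](O)C2 | intermediate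
3 | 4β-(2-ethoxyethoxy)-5,7,3′,4′-tetra-O-benzyl-(−)-epicatechin | c1c(OCc9ccccc9)cc(OCc9ccccc9)c2c1O[C@H](c3ccc(OCc9ccccc9)c(OCc9ccccc9)c3)[C@H](O)[C@H]2OCCOCC | intermediate
4 | 4β-(2-ethoxyethoxy)-3,5,7,3′,4′-penta-O-benzyl-(−)-epicatechin | c1c(OCc9ccccc9)cc(OCc9ccccc9)c2c1O[C@H](c3ccc(OCc9ccccc9)c(OCc9ccccc9)c3)[C@H](OCc9ccccc9)[C@H]2OCCOCC | intermediate
5 | 8-bromo-4β-(2-ethoxyethoxy)-3,5,7,3′,4′-penta-O-benzyl-(−)-epicatechin | Brc1c(OCc9ccccc9)cc(OCc9ccccc9)c2c1O[C@H](c3ccc(OCc9ccccc9)c(OCc9ccccc9)c3)[C@H](OCc9ccccc9)[C@H]2OCCOCC | intermediate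
6 | 3,5-bis(benzyloxy)phenol | Oc1cc(OCc9ccccc9)cc(OCc9ccccc9)c1 | starting material
7 | [3,5-bis(benzyloxy)phenoxy]triisopropylsilane | CC(C)[Si](C(C)C)(C(C)C)Oc1cc(OCc9ccccc9)cc(OCc9ccccc9)c1 | intermediate
8 | 8-bromo-3,5,7,3′,4′-penta-O-benzyl-4β-[2,6-bis(benzyloxy)-4-(triisopropylsilyloxy)phenyl]-(−)-epicatechin | Brc1c(OCc9ccccc9)cc(OCc9ccccc9)c2c1O[C@H](c3ccc(OCc9ccccc9)c(OCc9ccccc9)c3)[C@H](OCc9ccccc9)[C@H]2c1c(OCc9ccccc9)cc(O[Si](C(C)C)(C(C)C)C(C)C)cc1OCc9ccccc9 | intermediate
9 | 8-bromo-3,5,7,3′,4′-penta-O-benzyl-4β-[2,6-bis(benzyloxy)-4-hydroxyphenyl]-(−)-epicatechin | Brc1c(OCc9ccccc9)cc(OCc9ccccc9)c2c1O[C@H](c3ccc(OCc9ccccc9)c(OCc9ccccc9)c3)[C@H](OCc9ccccc9)[C@H]2c1c(OCc9ccccc9)cc(O)cc1OCc9ccccc9 | intermediate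
10 | 8-bromo-3,5,7,3′,4′-penta-O-benzyl-4β-[2,6-bis(benzyloxy)-3-formyl-4-hydroxyphenyl]-(−)-epicatechin | Brc1c(OCc9ccccc9)cc(OCc9ccccc9)c2c1O[C@H](c3ccc(OCc9ccccc9)c(OCc9ccccc9)c3)[C@H](OCc9ccccc9)[C@H]2c1c(OCc9ccccc9)cc(O)c(C=O)c1OCc9ccccc9 | intermediate
11 | 8-bromo-3,5,7,3′,4′-penta-O-benzyl-4β-[2,6-bis(benzyloxy)-4-hydroxy-3-(hydroxymethyl)phenyl]-(−)-epicatechin | Brc1c(OCc9ccccc9)cc(OCc9ccccc9)c2c1O[C@H](c3ccc(OCc9ccccc9)c(OCc9ccccc9)c3)[C@H](OCc9ccccc9)[C@H]2c1c(OCc9ccccc9)cc(O)c(CO)c1OCc9ccccc9 | intermediate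
12 | 3,4-bis(benzyloxy)benzaldehyde | O=Cc1ccc(OCc9ccccc9)c(OCc9ccccc9)c1 | starting material
13 | 1,2-bis(benzyloxy)-4-ethynylbenzene | C#Cc1ccc(OCc9ccccc9)c(OCc9ccccc9)c1 | intermediate
14 | pivalic acid | CC(C)(C)C(=O)O | starting material
15 | (Z)-2-[3,4-bis(benzyloxy)phenyl]vinyl pivalate | CC(C)(C)C(=O)O/C=C\c1ccc(OCc9ccccc9)c(OCc9ccccc9)c1 | intermediate
16 | ortho-quinone methide of the hydroxybenzyl alcohol (exocyclic CH2 on the former hydroxymethyl carbon, C=O on the former phenol carbon; not isolated) | Brc1c(OCc9ccccc9)cc(OCc9ccccc9)c2c1O[C@H](c3ccc(OCc9ccccc9)c(OCc9ccccc9)c3)[C@H](OCc9ccccc9)[C@H]2C1=C(OCc9ccccc9)C(=C)C(=O)C=C1OCc9ccccc9 | intermediate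
17 | [8-bromo-3,5,7,3′,4′-penta-O-benzyl-epicatechin]-(4β→6)-[5,7,3′,4′-tetra-O-benzyl-epicatechin 3-O-pivalate] | Brc1c(OCc9ccccc9)cc(OCc9ccccc9)c2c1O[C@H](c3ccc(OCc9ccccc9)c(OCc9ccccc9)c3)[C@H](OCc9ccccc9)[C@H]2c1c(OCc9ccccc9)cc2c(c1OCc9ccccc9)C[C@@H](OC(=O)C(C)(C)C)[C@@H](c3ccc(OCc9ccccc9)c(OCc9ccccc9)c3)O2 | intermediate
18 | [8-bromo-3,5,7,3′,4′-penta-O-benzyl-epicatechin]-(4β→6)-[5,7,3′,4′-tetra-O-benzyl-epicatechin] | Brc1c(OCc9ccccc9)cc(OCc9ccccc9)c2c1O[C@H](c3ccc(OCc9ccccc9)c(OCc9ccccc9)c3)[C@H](OCc9ccccc9)[C@H]2c1c(OCc9ccccc9)cc2c(c1OCc9ccccc9)C[C@@H](O)[C@@H](c3ccc(OCc9ccccc9)c(OCc9ccccc9)c3)O2 | intermediate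
19 | [8-bromo-3,5,7,3′,4′-penta-O-benzyl-epicatechin]-(4β→6)-[8-chloro-5,7,3′,4′-tetra-O-benzyl-epicatechin] | Brc1c(OCc9ccccc9)cc(OCc9ccccc9)c2c1O[C@H](c3ccc(OCc9ccccc9)c(OCc9ccccc9)c3)[C@H](OCc9ccccc9)[C@H]2c1c(OCc9ccccc9)c(Cl)c2c(c1OCc9ccccc9)C[C@@H](O)[C@@H](c3ccc(OCc9ccccc9)c(OCc9ccccc9)c3)O2 | intermediate
20 | aryllithium alkoxide (lithium on C8 of the upper unit, lithium alkoxide on O3 of the lower unit; not isolated) | [Li]c1c(OCc9ccccc9)cc(OCc9ccccc9)c2c1O[C@H](c3ccc(OCc9ccccc9)c(OCc9ccccc9)c3)[C@H](OCc9ccccc9)[C@H]2c1c(OCc9ccccc9)c(Cl)c2c(c1OCc9ccccc9)C[C@@H](O[Li])[C@@H](c3ccc(OCc9ccccc9)c(OCc9ccccc9)c3)O2 | intermediate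
21 | [3,5,7,3′,4′-penta-O-benzyl-epicatechin]-(4β→6)-[8-chloro-5,7,3′,4′-tetra-O-benzyl-epicatechin] | c1c(OCc9ccccc9)cc(OCc9ccccc9)c2c1O[C@H](c3ccc(OCc9ccccc9)c(OCc9ccccc9)c3)[C@H](OCc9ccccc9)[C@H]2c1c(OCc9ccccc9)c(Cl)c2c(c1OCc9ccccc9)C[C@@H](O)[C@@H](c3ccc(OCc9ccccc9)c(OCc9ccccc9)c3)O2 | intermediate
22 | 4-(benzyloxy)benzaldehyde | O=Cc1ccc(OCc9ccccc9)cc1 | starting material
23 | 1-(benzyloxy)-4-ethynylbenzene | C#Cc1ccc(OCc9ccccc9)cc1 | intermediate
24 | (Z)-2-[4-(benzyloxy)phenyl]vinyl pivalate | CC(C)(C)C(=O)O/C=C\c1ccc(OCc9ccccc9)cc1 | intermediate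
25 | 8-bromo-3,5,7,3′,4′-penta-O-benzyl-4β-[2,6-bis(benzyloxy)-3-bromo-5-formyl-4-hydroxyphenyl]-(−)-epicatechin | Brc1c(OCc9ccccc9)cc(OCc9ccccc9)c2c1O[C@H](c3ccc(OCc9ccccc9)c(OCc9ccccc9)c3)[C@H](OCc9ccccc9)[C@H]2c1c(OCc9ccccc9)c(Br)c(O)c(C=O)c1OCc9ccccc9 | intermediate
26 | 8-bromo-3,5,7,3′,4′-penta-O-benzyl-4β-[2,6-bis(benzyloxy)-3-bromo-4-hydroxy-5-(hydroxymethyl)phenyl]-(−)-epicatechin | Brc1c(OCc9ccccc9)cc(OCc9ccccc9)c2c1O[C@H](c3ccc(OCc9ccccc9)c(OCc9ccccc9)c3)[C@H](OCc9ccccc9)[C@H]2c1c(OCc9ccccc9)c(Br)c(O)c(CO)c1OCc9ccccc9 | intermediate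
27 | brominated ortho-quinone methide (exocyclic CH2 on the former hydroxymethyl carbon, C=O on the former phenol carbon, bromine on the carbon next to the carbonyl; not isolated) | Brc1c(OCc9ccccc9)cc(OCc9ccccc9)c2c1O[C@H](c3ccc(OCc9ccccc9)c(OCc9ccccc9)c3)[C@H](OCc9ccccc9)[C@H]2C1=C(OCc9ccccc9)C(=C)C(=O)C(Br)=C1OCc9ccccc9 | intermediate
28 | [8-bromo-3,5,7,3′,4′-penta-O-benzyl-epicatechin]-(4β→6)-[8-bromo-5,7,4′-tri-O-benzyl-epiafzelechin 3-O-pivalate] | Brc1c(OCc9ccccc9)cc(OCc9ccccc9)c2c1O[C@H](c3ccc(OCc9ccccc9)c(OCc9ccccc9)c3)[C@H](OCc9ccccc9)[C@H]2c1c(OCc9ccccc9)c(Br)c2c(c1OCc9ccccc9)C[C@@H](OC(=O)C(C)(C)C)[C@@H](c3ccc(OCc9ccccc9)cc3)O2 | intermediate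
29 | [8-bromo-3,5,7,3′,4′-penta-O-benzyl-epicatechin]-(4β→6)-[8-bromo-4β-(2-ethoxyethoxy)-5,7,4′-tri-O-benzyl-epiafzelechin 3-O-pivalate] | Brc1c(OCc9ccccc9)cc(OCc9ccccc9)c2c1O[C@H](c3ccc(OCc9ccccc9)c(OCc9ccccc9)c3)[C@H](OCc9ccccc9)[C@H]2c1c(OCc9ccccc9)c(Br)c2c(c1OCc9ccccc9)[C@H](OCCOCC)[C@@H](OC(=O)C(C)(C)C)[C@@H](c3ccc(OCc9ccccc9)cc3)O2 | intermediate
30 | [8-bromo-3,5,7,3′,4′-penta-O-benzyl-epicatechin]-(4β→6)-[8-bromo-5,7,4′-tri-O-benzyl-epiafzelechin 3-O-pivalate]-(4β→8)-[3,5,7,3′,4′-penta-O-benzyl-epicatechin]-(4β→6)-[8-chloro-5,7,3′,4′-tetra-O-benzyl-epicatechin] | c9ccccc9COc1ccc([C@H]2Oc3c(Br)c(OCc9ccccc9)c([C@H]4c5c(OCc9ccccc9)cc(OCc9ccccc9)c(Br)c5O[C@H](c5ccc(OCc9ccccc9)c(OCc9ccccc9)c5)[C@@H]4OCc9ccccc9)c(OCc9ccccc9)c3[C@H](c3c(OCc9ccccc9)cc(OCc9ccccc9)c4c3O[C@H](c3ccc(OCc9ccccc9)c(OCc9ccccc9)c3)[C@H](OCc9ccccc9)[C@H]4c3c(OCc9ccccc9)c(Cl)c4c(c3OCc9ccccc9)C[C@@H](O)[C@@H](c3ccc(OCc9ccccc9)c(OCc9ccccc9)c3)O4)[C@H]2OC(=O)C(C)(C)C)cc1 | intermediate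
31 | [8-bromo-3,5,7,3′,4′-penta-O-benzyl-epicatechin]-(4β→6)-[8-bromo-5,7,4′-tri-O-benzyl-epiafzelechin]-(4β→8)-[3,5,7,3′,4′-penta-O-benzyl-epicatechin]-(4β→6)-[8-chloro-5,7,3′,4′-tetra-O-benzyl-epicatechin] | c9ccccc9COc1ccc([C@H]2Oc3c(Br)c(OCc9ccccc9)c([C@H]4c5c(OCc9ccccc9)cc(OCc9ccccc9)c(Br)c5O[C@H](c5ccc(OCc9ccccc9)c(OCc9ccccc9)c5)[C@@H]4OCc9ccccc9)c(OCc9ccccc9)c3[C@H](c3c(OCc9ccccc9)cc(OCc9ccccc9)c4c3O[C@H](c3ccc(OCc9ccccc9)c(OCc9ccccc9)c3)[C@H](OCc9ccccc9)[C@H]4c3c(OCc9ccccc9)c(Cl)c4c(c3OCc9ccccc9)C[C@@H](O)[C@@H](c3ccc(OCc9ccccc9)c(OCc9ccccc9)c3)O4)[C@H]2O)cc1 | intermediate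
32 | CNP0103636.1 (epicatechin-(4β→6)-epiafzelechin-(4β→8)-epicatechin-(4β→6)-epicatechin) | Oc1ccc([C@H]2Oc3cc(O)c([C@H]4c5c(O)cc(O)cc5O[C@H](c5ccc(O)c(O)c5)[C@@H]4O)c(O)c3[C@H](c3c(O)cc(O)c4c3O[C@H](c3ccc(O)c(O)c3)[C@H](O)[C@H]4c3c(O)cc4c(c3O)C[C@@H](O)[C@@H](c3ccc(O)c(O)c3)O4)[C@H]2O)cc1 | target

## Step count and least certain steps

Total step count: 24. Longest linear sequence: 15 steps from 1 (steps 1–4, 6–9, 12–15, 22–24).

**Step 12 (key step).**
- What may go wrong: poor face selection, because the dienophile has no hydrogen-bond donor to anchor it to the phosphate; loss of the cis relation through bond rotation if a benzylic cation lives long enough; oligomerisation of the quinone methide if the enol ester is too weak a nucleophile.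
- Fallback (known chemistry): the lower unit is taken from natural material instead of being built. It sets out from 2 and 5. Compound 2 is chlorinated at C8 (NCS, CH2Cl2, low temperature) to 8-chloro-5,7,3′,4′-tetra-O-benzyl-(−)-epicatechin F1. F1 in excess and 5 are then coupled with Me3SiOTf in CH2Cl2 at −78 °C. With C8 of the nucleophile blocked, the C4 cation from 5 can only reach C6, trans to its 3-benzyloxy group. The product is 19, where the route is rejoined. The price is a slower Friedel–Crafts step at the hindered C6.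

**Step 20.**
- What may go wrong: the same processes as in step 12, now with the 4-benzyloxyphenyl dienophile; in addition the bromine next to the phenolic oxygen may slow ring closure or hinder binding to the catalyst.
- Fallback (known chemistry): it sets out from 5 and from purchased (−)-epiafzelechin F2. Benzylation of its three phenols (BnBr, K2CO3, DMF) gives 5,7,4′-tri-O-benzyl-(−)-epiafzelechin F3. Acylation (t-BuCOCl, pyridine, 4-dimethylaminopyridine) gives 5,7,4′-tri-O-benzyl-(−)-epiafzelechin 3-O-pivalate F4, and bromination with NBS gives 8-bromo-5,7,4′-tri-O-benzyl-(−)-epiafzelechin 3-O-pivalate F5. F5 in excess and 5 are coupled with Me3SiOTf in CH2Cl2 at low temperature. With C8 blocked, the cation from 5 can only bond to C6 of F5, and the product is 28, where the route is rejoined.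

**Step 6.**
- What may go wrong: attack of the C4 cation at a carbon ortho to the silyloxy group if shielding by the silyl group is not enough, which would give a constitutional isomer that cannot lead to the 4→6 link.
- Fallback: the site question is removed by symmetry. It sets out from 5, which is coupled with an excess of phloroglucinol F6 (BF3·OEt2, THF/CH2Cl2, 0 °C). All three ring carbons are equivalent, so only 8-bromo-3,5,7,3′,4′-penta-O-benzyl-4β-(2,4,6-trihydroxyphenyl)-(−)-epicatechin F7 can form. Its para hydroxyl is the only unhindered one and is silylated selectively (i-Pr3SiCl, 1 equiv, imidazole) to 8-bromo-3,5,7,3′,4′-penta-O-benzyl-4β-[2,6-dihydroxy-4-(triisopropylsilyloxy)phenyl]-(−)-epicatechin F8. The two flanking phenols are then benzylated under Mitsunobu conditions (BnOH, PPh3, diisopropyl azodicarboxylate) to give 8.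

**Step 22.**
- What may go wrong: slow capture of a cation at a congested C4 (its 5-benzyloxy neighbour is buttressed by the upper unit), which gives time for acid-induced cleavage and scrambling of the existing interflavan bonds or for attack at C6 of the nucleophile.
- Fallback: the cation is generated by soft activation of a sulfide instead of hard activation of an ether. It sets out from 29, which is treated briefly with BnSH and BF3·OEt2 at −40 °C to give [8-bromo-3,5,7,3′,4′-penta-O-benzyl-epicatechin]-(4β→6)-[4β-(benzylthio)-8-bromo-5,7,4′-tri-O-benzyl-epiafzelechin 3-O-pivalate] F9. F9 and 21 are then coupled with AgBF4 in THF at 0 °C, a thiophilic promoter that leaves the other interflavan bonds alone, and give 30.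

**Step 24.**
- What may go wrong: incomplete hydrogenolysis of the electron-rich aryl chloride and slowing of the catalyst by halide, leaving partly halogenated or partly benzylated polyphenols that cannot be separated.
- Fallback: the two tasks are separated. It sets out from 31, whose three carbon–halogen bonds are reduced first under homogeneous conditions (Pd(OAc)2, P(t-Bu)3, HCO2Na, DMF, 80 °C) to the halogen-free heptadeca-O-benzyl tetramer F10. Hydrogenolysis of F10 (H2, Pd(OH)2/C, THF/MeOH/H2O) then gives 32.

## Further compounds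

F1 | step 12 | 8-chloro-5,7,3′,4′-tetra-O-benzyl-(−)-epicatechin | Clc1c(OCc9ccccc9)cc(OCc9ccccc9)c2c1O[C@H](c3ccc(OCc9ccccc9)c(OCc9ccccc9)c3)[C@H](O)C2
F2 | step 20 | (−)-epiafzelechin (purchased) | O[C@@H]1Cc2c(O)cc(O)cc2O[C@@H]1c3ccc(O)cc3
F3 | step 20 | 5,7,4′-tri-O-benzyl-(−)-epiafzelechin | c1c(OCc9ccccc9)cc(OCc9ccccc9)c2c1O[C@H](c3ccc(OCc9ccccc9)cc3)[C@H](O)C2
F4 | step 20 | 5,7,4′-tri-O-benzyl-(−)-epiafzelechin 3-O-pivalate | c1c(OCc9ccccc9)cc(OCc9ccccc9)c2c1O[C@H](c3ccc(OCc9ccccc9)cc3)[C@H](OC(=O)C(C)(C)C)C2
F5 | step 20 | 8-bromo-5,7,4′-tri-O-benzyl-(−)-epiafzelechin 3-O-pivalate | Brc1c(OCc9ccccc9)cc(OCc9ccccc9)c2c1O[C@H](c3ccc(OCc9ccccc9)cc3)[C@H](OC(=O)C(C)(C)C)C2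
F6 | step 6 | phloroglucinol (purchased) | Oc1cc(O)cc(O)c1
F7 | step 6 | 8-bromo-3,5,7,3′,4′-penta-O-benzyl-4β-(2,4,6-trihydroxyphenyl)-(−)-epicatechin | Brc1c(OCc9ccccc9)cc(OCc9ccccc9)c2c1O[C@H](c3ccc(OCc9ccccc9)c(OCc9ccccc9)c3)[C@H](OCc9ccccc9)[C@H]2c1c(O)cc(O)cc1O
F8 | step 6 | 8-bromo-3,5,7,3′,4′-penta-O-benzyl-4β-[2,6-dihydroxy-4-(triisopropylsilyloxy)phenyl]-(−)-epicatechin | Brc1c(OCc9ccccc9)cc(OCc9ccccc9)c2c1O[C@H](c3ccc(OCc9ccccc9)c(OCc9ccccc9)c3)[C@H](OCc9ccccc9)[C@H]2c1c(O)cc(O[Si](C(C)C)(C(C)C)C(C)C)cc1O
F9 | step 22 | [8-bromo-3,5,7,3′,4′-penta-O-benzyl-epicatechin]-(4β→6)-[4β-(benzylthio)-8-bromo-5,7,4′-tri-O-benzyl-epiafzelechin 3-O-pivalate] | Brc1c(OCc9ccccc9)cc(OCc9ccccc9)c2c1O[C@H](c3ccc(OCc9ccccc9)c(OCc9ccccc9)c3)[C@H](OCc9ccccc9)[C@H]2c1c(OCc9ccccc9)c(Br)c2c(c1OCc9ccccc9)[C@H](SCc9ccccc9)[C@@H](OC(=O)C(C)(C)C)[C@@H](c3ccc(OCc9ccccc9)cc3)O2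
F10 | step 24 | halogen-free heptadeca-O-benzyl tetramer with free 3-hydroxyls on the epiafzelechin unit and on the terminal epicatechin unit | c9ccccc9COc1ccc([C@H]2Oc3cc(OCc9ccccc9)c([C@H]4c5c(OCc9ccccc9)cc(OCc9ccccc9)cc5O[C@H](c5ccc(OCc9ccccc9)c(OCc9ccccc9)c5)[C@@H]4OCc9ccccc9)c(OCc9ccccc9)c3[C@H](c3c(OCc9ccccc9)cc(OCc9ccccc9)c4c3O[C@H](c3ccc(OCc9ccccc9)c(OCc9ccccc9)c3)[C@H](OCc9ccccc9)[C@H]4c3c(OCc9ccccc9)cc4c(c3OCc9ccccc9)C[C@@H](O)[C@@H](c3ccc(OCc9ccccc9)c(OCc9ccccc9)c3)O4)[C@H]2O)cc1
A1 | alternative 1 | penta-O-benzyl-epicatechin bonded 4β to a 2,6-bis(benzyloxy)-4-(triisopropylsilyloxy)phenyl group | CC(C)[Si](C(C)C)(C(C)C)Oc1cc(OCc6ccccc6)c(c(OCc6ccccc6)c1)[C@H]4c5c(OCc6ccccc6)cc(OCc6ccccc6)cc5O[C@H](c5ccc(OCc6ccccc6)c(OCc6ccccc6)c5)[C@@H]4OCc6ccccc6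
A2 | alternative 2 | ortho-hydroxyaryl ketone, open form of unit 4 with the C2 and C3 oxygens as acetonide | Brc3c(OCc6ccccc6)cc(OCc6ccccc6)c4c3O[C@H](c3ccc(OCc6ccccc6)c(OCc6ccccc6)c3)[C@H](OCc6ccccc6)[C@H]4c3c(OCc6ccccc6)cc(O)c(c3OCc6ccccc6)C(=O)[C@H]1OC(C)(C)O[C@H]1c2ccc(OCc6ccccc6)c(OCc6ccccc6)c2
A3 | alternative 3 | unit 2 as its 3-benzyloxy-2-hydroxychroman (lactol, both anomers) with both interflavan links in place | OC2Oc3cc(OCc6ccccc6)c([C@H]4c5c(OCc6ccccc6)cc(OCc6ccccc6)cc5O[C@H](c5ccc(OCc6ccccc6)c(OCc6ccccc6)c5)[C@@H]4OCc6ccccc6)c(OCc6ccccc6)c3[C@H](c3c(OCc6ccccc6)cc(OCc6ccccc6)c4c3O[C@H](c3ccc(OCc6ccccc6)c(OCc6ccccc6)c3)[C@H](OCc6ccccc6)[C@H]4c3c(OCc6ccccc6)cc4c(c3OCc6ccccc6)C[C@@H](OCc6ccccc6)[C@@H](c3ccc(OCc6ccccc6)c(OCc6ccccc6)c3)O4)[C@H]2OCc6ccccc6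
A4 | alternative 3 | benzyloxyacetaldehyde | O=CCOCc1ccccc1
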